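Start from the winter run: midnight has its charge, 0.200 M of starting material, and its temperature, so midnight's question is winter's curve read at 45 min.

| flask | starting material | product | time |
|---|---|---|---|
| noon | 0.500 M |  |  |
| winter | 0.200 M |  |  |
| summer | 1.00 M |  |  |
| dawn | 0.500 M | 0.150 M |  |
| midnight | 0.200 M |  | 45 min |

| noon run: time / min | noon run: [product] / M | winter run: time / min | winter run: [product] / M | summer run: time / min | summer run: [product] / M | dawn run: time / min | dawn run: [product] / M |
|---|---|---|---|---|---|---|---|
| 3.4 | 0.029 | 3.4 | 0.001 | 3.4 | 0.060 | 3.4 | 0.191 |
| 10 | 0.067 | 10 | 0.035 | 10 | 0.148 | 10 | 0.251 |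
| 20 | 0.126 | 20 | 0.055 | 20 | 0.231 | 20 | 0.321 |
| 31 | 0.182 | 31 | 0.071 | 31 | 0.305 | 31 | 0.359 |
| 45 | 0.202 | 45 | 0.103 | 45 | 0.351 | 45 | 0.411 |

(standard deviation of a reading: 0.005 M)

- the power of [starting material] that the first rate follows, about the charge of the noon run; measure it at two percent of starting material made into product (one fixed amount of product, the same in the runs compared)
- product in the midnight run at 45 min, as a share of the starting material charged

- Overall: starting material -> product.
- Constant volume, constant temperature.
- An order is taken over about fifteen percent of the charge, up and down.

Work with the fraction left, not the fraction made. Divide the logarithm of the charge over what is not yet product by the time; this is the fraction-left constant, the usual apparent first-order constant: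

k = ln(charge / (charge − [product])) / t

Now run the flasks in slow motion. First instants, at 10 min: the noon run reads 0.0144 min⁻¹, and the summer run, with twice the charge, reads 0.0160 min⁻¹. A constant that barely moves as the charge doubles means a rate nearly proportional to [starting material], so I take the order as near one.

Middle: by 10 min the readings of the dawn run show 0.101 M newly made beyond the product charged, more than the 0.067 M of the noon run, so watch product once it has built up.

End: the noon constant sags from 0.0145 min⁻¹ at 20 min to 0.0115 min⁻¹ at 45 min. For midnight, take the late winter readings:

k at 31 min = 0.0141 min⁻¹; k at 45 min = 0.0161 min⁻¹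

mean k = 0.0151 min⁻¹

share at 45 min = 1 − exp(−k t) = 49.3%

Carry this 0.0151 min⁻¹, the late fraction-left constant of the winter charge.

My own reckoning stands at 49.3%; the forecast gives order 0.95 and 49%, on the ground that “The midnight run repeats winter's conditions”.

The simulation gives order 1.0 and 48.4%, and both values of the forecast stand within their margins.

    starting material → product (0.008820 min⁻¹)
    starting material + product → 2 product (0.04836 L mol⁻¹ min⁻¹)
    starting material → product (0.009060 min⁻¹)
    2 starting material → homo dimer (0.04320 L mol⁻¹ min⁻¹)

Turn the midnight share back into its constant: 0.0147 min⁻¹. Now strike the path from starting material to product: midnight falls from 48.4% to 28.6%, and its constant drops to 0.00749 min⁻¹, about half. Take the carried 0.0151 min⁻¹ to the noon run: at 19.0 min, where product stands at a quarter of the charge, it gives a share of 24.9%, but at 73.8 min, where product stands at half of the charge, it gives 67.2%.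

The readings are calculated for substances that don't exist; the scatter is artificial.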